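Remark: flavan numbering (O1, C2–C4, C4a, C5–C8, C8a) is used for every unit; the upper, middle and lower units are the epicatechin, epifisetinidol and catechin units of the target, and β means the face opposite to ring B at C2.

**Retrosynthetic overview**
1. The target is epicatechin-(4β→8)-epifisetinidol-(4β→8)-catechin; the last C–C bond made is C4(middle)–C8(catechin), by Friedel–Crafts coupling after oxidative activation of C4, followed by global debenzylation.
2. The middle unit is cut at O1–C8a and C4–C4a. Its ring A is a resorcinol (oxygen on C7 and C8a, upper unit on C8 between them), so it is carried as cyclohexane-1,3-dione: C8 is the dione C2, C8a a carbonyl carbon and C4a its α-methylene.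
3. The O1–C2–C3–C4 chain is an Evans syn-glycolate aldol product that brings C2 and C3 in the 2,3-cis configuration; C4 is its aldehyde carbon.
4. The C4(upper)–C8 bond comes from SN1 alkylation of the dione C2 with an oxidatively activated, benzylated epicatechin.
5. Ring order: the rings of the upper and lower units come from epicatechin and catechin; the pyran ring of the middle unit is closed, and its ring A aromatised, in the key step (dione + aldehyde → aryl ether + CH2, no redox reagent).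

Key step: step 10

**Route**

Step 1
Reactants: 1 (−)-epicatechin
Product: 2 5,7,3′,4′-tetra-O-benzyl-(−)-epicatechin
Conditions: BnBr (4.4 equiv), K2CO3, DMF, 0 → 23 °C
Reagents that add atoms: benzyl bromide, BrCc1ccccc1
Why: Williamson etherification under carbonate conditions should alkylate only the four phenols and leave the secondary 3-OH, C2 and C3 untouched.

Step 2
Reactants: 2 5,7,3′,4′-tetra-O-benzyl-(−)-epicatechin
Product: 3 5,7,3′,4′-tetra-O-benzyl-4β-(2-ethoxyethoxy)epicatechin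
Conditions: DDQ (2 equiv), 2-ethoxyethanol (5 equiv), CH2Cl2, 23 °C
Reagents that add atoms: 2-ethoxyethanol, CCOCCO
Why: DDQ hydride abstraction from C4 (benzylic to the trioxygenated ring A) gives the flavan-4-yl cation, which the alcohol should capture on the β face, trans to the C3 oxygen, in the known oxidative C4 etherification of benzylated flavan-3-ols.

Step 3
Reactants: 3 5,7,3′,4′-tetra-O-benzyl-4β-(2-ethoxyethoxy)epicatechin
Product: 4 3,5,7,3′,4′-penta-O-benzyl-4β-(2-ethoxyethoxy)epicatechin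
Conditions: NaH, BnBr, Bu4NI (cat.), DMF, 0 → 23 °C
Reagents that add atoms: benzyl bromide, BrCc1ccccc1
Why: Williamson etherification of the secondary alkoxide masks the 3-OH, which would otherwise quench the dianion of step 10 and could close a five-membered ring onto C8a in its acidic phase.

Step 4
Reactants: 4 3,5,7,3′,4′-penta-O-benzyl-4β-(2-ethoxyethoxy)epicatechin; 5 cyclohexane-1,3-dione
Product: 6 2-(3,5,7,3′,4′-penta-O-benzylepicatechin-4β-yl)cyclohexane-1,3-dione
Conditions: 5 (4 equiv), BF3·OEt2 (0.5 equiv), CH2Cl2/THF, −40 → 0 °C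
Reagents that add atoms: none
Why: Lewis-acid ionisation of the C4 ether gives the flavan-4-yl cation, which the enol of 5 should attack through its C2 (Friedel–Crafts-type SN1 alkylation of a 1,3-dicarbonyl compound) anti to the 3-OBn group, setting C4 of the upper unit as 4β, while O-alkylation is reversible under these conditions.

Step 5
Reactants: 7 (S)-4-benzyloxazolidin-2-one; 8 (benzyloxy)acetyl chloride
Product: 9 (S)-4-benzyl-3-[(benzyloxy)acetyl]oxazolidin-2-one
Conditions: n-BuLi, THF, −78 °C; then 8, −78 → 0 °C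
Reagents that add atoms: none
Why: N-acylation of the lithiated oxazolidinone is the standard preparation of the acylated auxiliary.

Step 6
Reactants: 9 (S)-4-benzyl-3-[(benzyloxy)acetyl]oxazolidin-2-one; 10 3,4-bis(benzyloxy)benzaldehyde
Product: 11 (S)-4-benzyl-3-{(2S,3R)-2-(benzyloxy)-3-[3,4-bis(benzyloxy)phenyl]-3-hydroxypropanoyl}oxazolidin-2-one
Conditions: Bu2BOTf, Et3N, CH2Cl2, −78 → 0 °C; then pH 7 phosphate buffer, MeOH, H2O2
Reagents that add atoms: none
Why: Evans syn-aldol reaction, in which the Z boron enolate reacts through a closed chair transition state on the face opposite to the benzyl group of the auxiliary and so should set both new centres (2S,3R, syn), the future C3 and C2 of the middle unit.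

Step 7
Reactants: 11 (S)-4-benzyl-3-{(2S,3R)-2-(benzyloxy)-3-[3,4-bis(benzyloxy)phenyl]-3-hydroxypropanoyl}oxazolidin-2-one
Product: 12 (2S,3R)-2-(benzyloxy)-3-[3,4-bis(benzyloxy)phenyl]-3-hydroxy-N-methoxy-N-methylpropanamide
Conditions: MeNH(OMe)·HCl, AlMe3, THF, −20 → 0 °C; then aq. KNaC4H4O6
Reagents that add atoms: N,O-dimethylhydroxylamine hydrochloride, CNOC.Cl
Why: aluminium amide transamidation of the β-hydroxy imide (Weinreb amide formation) removes the auxiliary without touching either stereocentre.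

Step 8
Reactants: 12 (2S,3R)-2-(benzyloxy)-3-[3,4-bis(benzyloxy)phenyl]-3-hydroxy-N-methoxy-N-methylpropanamide
Product: 13 (2S,3R)-2-(benzyloxy)-3-[3,4-bis(benzyloxy)phenyl]-N-methoxy-N-methyl-3-[(triethylsilyl)oxy]propanamide
Conditions: Et3SiCl, imidazole, DMF, 0 → 23 °C
Reagents that add atoms: chlorotriethylsilane, CC[Si](Cl)(CC)CC
Why: silylation masks the future O1 as an acid-labile ether, so that it neither quenches the dianion nor opens a retro-aldol path in step 10.

Step 9
Reactants: 13 (2S,3R)-2-(benzyloxy)-3-[3,4-bis(benzyloxy)phenyl]-N-methoxy-N-methyl-3-[(triethylsilyl)oxy]propanamide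
Product: 14 (2S,3R)-2-(benzyloxy)-3-[3,4-bis(benzyloxy)phenyl]-3-[(triethylsilyl)oxy]propanal
Conditions: i-Bu2AlH, THF, −78 °C; then aq. KNaC4H4O6
Reagents that add atoms: none
Why: the chelated tetrahedral aluminium adduct of the Weinreb amide collapses only on work-up, so reduction should stop at the aldehyde, which is used at once to avoid epimerisation α to the formyl group.

Step 10
Reactants: 6 2-(3,5,7,3′,4′-penta-O-benzylepicatechin-4β-yl)cyclohexane-1,3-dione; 14 (2S,3R)-2-(benzyloxy)-3-[3,4-bis(benzyloxy)phenyl]-3-[(triethylsilyl)oxy]propanal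
Product: 17 7-hydroxy biflavan (3,3′,4′-tri-O-benzylepifisetinidol bearing the penta-O-benzylepicatechin-4β-yl group at C8), via aldol adduct 15 (not isolated), via bicyclic vinylogous ester 16 (not isolated)
Conditions: 6, LiN(i-Pr)2 (2.3 equiv), THF–DMPU, −78 → 0 °C; 14 (1.3 equiv), −78 °C; then TsOH·H2O (3.5 equiv), −78 → 40 °C
Reagents that add atoms: none
Why: Proposed new method: the dilithium dianion of 6 attacks aldehyde 14 through its γ-carbon, the future C4a (C4a–C4 bond, a β-dicarbonyl dianion aldol addition whose closest known type is the C4 alkylation of cyclohexane-1,3-dione dianions), and on acidification the silyl ether falls off and the freed C2 hydroxyl (O1) condenses with the neighbouring carbonyl C8a (O1–C8a bond, the known cyclodehydration of δ-hydroxy-β-diketones to dihydropyranones) to give 16. Acid-catalysed loss of the C4 hydroxyl through the extended enol of 16 then gives a dienone with a C4=C4a double bond, an isoaromatic tautomer that moves H from C6 to the C7 oxygen and from C5 to C4 to become phenol 17, so that the dione level of ring A and the aldehyde level of C4 are traded for an arene and a methylene without any redox reagent, as in the known isomerisation of 6-alkylidene-3-alkoxycyclohexenones to resorcinol ethers and, for the pairing of a carbonyl carbon and its α-carbon with a heteroatom–C–C–CHO partner, the Friedländer condensation. The only ring closed is the pyran ring, by 6-exo-trig attack of O1 on C8a followed by dehydration, while ring A is not formed but aromatised. No stereocentre is created: the carbinol and ring-fusion centres of 15 and 16 are destroyed, and C2 and C3 of the middle unit are carried over from 11 because neither is enolisable, the C2–O1 bond is never broken and the equatorial H3 of the 2,3-cis series is poorly aligned for loss from the C4 cation. The step needs regioselectivity (O1 ortho to C4, upper unit between the two oxygens), which is secured because the upper unit sits on the C2 of the dione that lies between two equivalent carbonyls and O1 can reach only the carbonyl next to the carbon that made the C–C bond, so attack at either α-methylene leads to the same arene. It also needs O1 to close before the C4 hydroxyl is lost, which the fast six-ring cycloketalisation of a β-diketone and the benzyl group on O3 (no five-ring alternative) should secure.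

Step 11
Reactants: 17 7-hydroxy biflavan
Product: 18 nona-O-benzyl epicatechin-(4β→8)-epifisetinidol
Conditions: BnBr, K2CO3, DMF, 40 °C
Reagents that add atoms: benzyl bromide, BrCc1ccccc1
Why: Williamson etherification of the only free phenol, so that the following oxidation meets a fully etherified substrate.

Step 12
Reactants: 18 nona-O-benzyl epicatechin-(4β→8)-epifisetinidol
Product: 19 nona-O-benzyl epicatechin-(4β→8)-[4β-(2-ethoxyethoxy)epifisetinidol]
Conditions: DDQ (1.5 equiv), 2-ethoxyethanol (5 equiv), CH2Cl2, 23 °C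
Reagents that add atoms: 2-ethoxyethanol, CCOCCO
Why: the oxidative C4 etherification of step 2, a reaction type also known for 4-arylflavan-3-ol and biflavanoid ethers, should take the axial hydrogen of the middle-unit C4 methylene (aligned with ring A, para to 7-OBn and ortho to O1) in preference to the hindered, poorly aligned tertiary C4–H of the upper unit, and the new centre (expected 4β) is ionised again in step 14.

Step 13
Reactants: 20 (+)-catechin
Product: 21 5,7,3′,4′-tetra-O-benzyl-(+)-catechin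
Conditions: BnBr (4.4 equiv), K2CO3, DMF, 0 → 23 °C
Reagents that add atoms: benzyl bromide, BrCc1ccccc1
Why: Williamson etherification of the four phenols only, as in step 1.

Step 14
Reactants: 19 nona-O-benzyl epicatechin-(4β→8)-[4β-(2-ethoxyethoxy)epifisetinidol]; 21 5,7,3′,4′-tetra-O-benzyl-(+)-catechin
Product: 22 trideca-O-benzyl epicatechin-(4β→8)-epifisetinidol-(4β→8)-catechin (3-OH of the catechin unit free)
Conditions: 21 (4 equiv), Me3SiOTf (0.5 equiv), CH2Cl2, −78 °C; then Et3N
Reagents that add atoms: none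
Why: Lewis-acid-mediated Friedel–Crafts interflavan coupling in which the middle-unit C4 cation (stabilised by 7-OBn and O1) should be attacked by C8 of 21, the most nucleophilic position of its ring A, anti to the axial 3-OBn group, setting the last stereocentre as 4β (3,4-trans) as is general for 2,3-cis flavan-4-yl cations, while the excess of 21 suppresses self-condensation.

Step 15
Reactants: 22 trideca-O-benzyl epicatechin-(4β→8)-epifisetinidol-(4β→8)-catechin
Product: 23 epicatechin-(4β→8)-epifisetinidol-(4β→8)-catechin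
Conditions: H2 (1 atm), Pd(OH)2/C, THF/MeOH/H2O, 23 °C
Reagents that add atoms: none
Why: hydrogenolysis of all thirteen benzyl ethers under neutral conditions should leave the interflavan bonds, the benzylic C2–O1 bonds and every stereocentre intact.

**Compound list**

1 | (−)-epicatechin, (2R,3R)-2-(3,4-dihydroxyphenyl)chromane-3,5,7-triol | O[C@@H]1Cc2c(O)cc(O)cc2O[C@@H]1c1ccc(O)c(O)c1 | starting material
2 | 5,7,3′,4′-tetra-O-benzyl-(−)-epicatechin | O[C@@H]1Cc2c(OCc3ccccc3)cc(OCc3ccccc3)cc2O[C@@H]1c1ccc(OCc2ccccc2)c(OCc2ccccc2)c1 | intermediate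
3 | 5,7,3′,4′-tetra-O-benzyl-4β-(2-ethoxyethoxy)epicatechin (2R,3R,4S; 2,3-cis-3,4-trans) | CCOCCO[C@H]1c2c(OCc3ccccc3)cc(OCc3ccccc3)cc2O[C@H](c2ccc(OCc3ccccc3)c(OCc3ccccc3)c2)[C@@H]1O | intermediate
4 | 3,5,7,3′,4′-penta-O-benzyl-4β-(2-ethoxyethoxy)epicatechin | CCOCCO[C@H]1c2c(OCc3ccccc3)cc(OCc3ccccc3)cc2O[C@H](c2ccc(OCc3ccccc3)c(OCc3ccccc3)c2)[C@@H]1OCc1ccccc1 | intermediate
5 | cyclohexane-1,3-dione | O=C1CCCC(=O)C1 | starting material
6 | 2-(3,5,7,3′,4′-penta-O-benzylepicatechin-4β-yl)cyclohexane-1,3-dione (drawn as the enol) | O=C1CCCC(O)=C1[C@H]1c2c(OCc3ccccc3)cc(OCc3ccccc3)cc2O[C@H](c2ccc(OCc3ccccc3)c(OCc3ccccc3)c2)[C@@H]1OCc1ccccc1 | intermediate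
7 | (S)-4-benzyloxazolidin-2-one | O=C1N[C@@H](Cc2ccccc2)CO1 | starting material
8 | (benzyloxy)acetyl chloride | O=C(Cl)COCc1ccccc1 | starting material
9 | (S)-4-benzyl-3-[(benzyloxy)acetyl]oxazolidin-2-one | O=C(COCc1ccccc1)N1C(=O)OC[C@@H]1Cc1ccccc1 | intermediate
10 | 3,4-bis(benzyloxy)benzaldehyde | O=Cc1ccc(OCc2ccccc2)c(OCc2ccccc2)c1 | starting material
11 | (S)-4-benzyl-3-{(2S,3R)-2-(benzyloxy)-3-[3,4-bis(benzyloxy)phenyl]-3-hydroxypropanoyl}oxazolidin-2-one | O[C@H](c1ccc(OCc2ccccc2)c(OCc2ccccc2)c1)[C@H](OCc1ccccc1)C(=O)N1C(=O)OC[C@@H]1Cc1ccccc1 | intermediate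
12 | (2S,3R)-2-(benzyloxy)-3-[3,4-bis(benzyloxy)phenyl]-3-hydroxy-N-methoxy-N-methylpropanamide | O[C@H](c1ccc(OCc2ccccc2)c(OCc2ccccc2)c1)[C@H](OCc1ccccc1)C(=O)N(C)OC | intermediate
13 | (2S,3R)-2-(benzyloxy)-3-[3,4-bis(benzyloxy)phenyl]-N-methoxy-N-methyl-3-[(triethylsilyl)oxy]propanamide | CC[Si](CC)(CC)O[C@H](c1ccc(OCc2ccccc2)c(OCc2ccccc2)c1)[C@H](OCc1ccccc1)C(=O)N(C)OC | intermediate
14 | (2S,3R)-2-(benzyloxy)-3-[3,4-bis(benzyloxy)phenyl]-3-[(triethylsilyl)oxy]propanal | CC[Si](CC)(CC)O[C@H](c1ccc(OCc2ccccc2)c(OCc2ccccc2)c1)[C@H](OCc1ccccc1)C=O | intermediate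
15 | aldol adduct: 4-[2-(benzyloxy)-3-(3,4-dibenzyloxyphenyl)-1-hydroxy-3-(triethylsilyloxy)propyl]-2-(penta-O-benzylepicatechin-4β-yl)cyclohexane-1,3-dione (enol form; O-bearing chain centres as in 14, new carbinol and ring centres as a mixture) | O=C1C(C(O)[C@@H](OCc2ccccc2)[C@H](O[Si](CC)(CC)CC)c2ccc(OCc3ccccc3)c(OCc3ccccc3)c2)CCC(O)=C1[C@H]1c2c(OCc3ccccc3)cc(OCc3ccccc3)cc2O[C@H](c2ccc(OCc3ccccc3)c(OCc3ccccc3)c2)[C@@H]1OCc1ccccc1 | intermediate (not isolated)
16 | bicyclic vinylogous ester: (2R,3R)-3-(benzyloxy)-2-[3,4-bis(benzyloxy)phenyl]-4-hydroxy-8-(penta-O-benzylepicatechin-4β-yl)-2,3,4,4a,5,6-hexahydro-7H-chromen-7-one (mixture at C4 and C4a) | O=C1CCC2C(O)[C@@H](OCc3ccccc3)[C@@H](c3ccc(OCc4ccccc4)c(OCc4ccccc4)c3)OC2=C1[C@H]1c2c(OCc3ccccc3)cc(OCc3ccccc3)cc2O[C@H](c2ccc(OCc3ccccc3)c(OCc3ccccc3)c2)[C@@H]1OCc1ccccc1 | intermediate (not isolated)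
17 | (2R,3R)-3-(benzyloxy)-2-[3,4-bis(benzyloxy)phenyl]-8-(3,5,7,3′,4′-penta-O-benzylepicatechin-4β-yl)chroman-7-ol (octa-O-benzyl epicatechin-(4β→8)-epifisetinidol, 7-OH of the middle unit free) | Oc1ccc2C[C@@H](OCc3ccccc3)[C@@H](c3ccc(OCc4ccccc4)c(OCc4ccccc4)c3)Oc2c1[C@H]1c2c(OCc3ccccc3)cc(OCc3ccccc3)cc2O[C@H](c2ccc(OCc3ccccc3)c(OCc3ccccc3)c2)[C@@H]1OCc1ccccc1 | intermediate
18 | nona-O-benzyl epicatechin-(4β→8)-epifisetinidol (7-O-benzyl ether of 17) | c1ccccc1COc1ccc2C[C@@H](OCc3ccccc3)[C@@H](c3ccc(OCc4ccccc4)c(OCc4ccccc4)c3)Oc2c1[C@H]1c2c(OCc3ccccc3)cc(OCc3ccccc3)cc2O[C@H](c2ccc(OCc3ccccc3)c(OCc3ccccc3)c2)[C@@H]1OCc1ccccc1 | intermediate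
19 | nona-O-benzyl epicatechin-(4β→8)-[4β-(2-ethoxyethoxy)epifisetinidol] (middle unit 2R,3R,4S) | c1ccccc1COc1ccc2[C@H](OCCOCC)[C@@H](OCc3ccccc3)[C@@H](c3ccc(OCc4ccccc4)c(OCc4ccccc4)c3)Oc2c1[C@H]1c2c(OCc3ccccc3)cc(OCc3ccccc3)cc2O[C@H](c2ccc(OCc3ccccc3)c(OCc3ccccc3)c2)[C@@H]1OCc1ccccc1 | intermediate
20 | (+)-catechin, (2R,3S)-2-(3,4-dihydroxyphenyl)chromane-3,5,7-triol | O[C@H]1Cc2c(O)cc(O)cc2O[C@@H]1c1ccc(O)c(O)c1 | starting material
21 | 5,7,3′,4′-tetra-O-benzyl-(+)-catechin | O[C@H]1Cc2c(OCc3ccccc3)cc(OCc3ccccc3)cc2O[C@@H]1c1ccc(OCc2ccccc2)c(OCc2ccccc2)c1 | intermediate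
22 | trideca-O-benzyl epicatechin-(4β→8)-epifisetinidol-(4β→8)-catechin (all phenols and the 3-OH of the upper and middle units benzylated; 3-OH of the catechin unit free) | c1ccccc1COc1ccc2[C@H](c3c(OCc4ccccc4)cc(OCc4ccccc4)c4c3O[C@H](c3ccc(OCc5ccccc5)c(OCc5ccccc5)c3)[C@@H](O)C4)[C@@H](OCc3ccccc3)[C@@H](c3ccc(OCc4ccccc4)c(OCc4ccccc4)c3)Oc2c1[C@H]1c2c(OCc3ccccc3)cc(OCc3ccccc3)cc2O[C@H](c2ccc(OCc3ccccc3)c(OCc3ccccc3)c2)[C@@H]1OCc1ccccc1 | intermediate
23 | epicatechin-(4β→8)-epifisetinidol-(4β→8)-catechin | Oc1cc(O)c2c(c1)O[C@H](c1ccc(O)c(O)c1)[C@H](O)[C@H]2c1c(O)ccc2c1O[C@H](c1ccc(O)c(O)c1)[C@H](O)[C@H]2c1c(O)cc(O)c2c1O[C@H](c1ccc(O)c(O)c1)[C@@H](O)C2 | target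

**Step count and risks**

Total: 15 steps. Longest linear sequence: 10 steps (steps 5, 6, 7, 8, 9, 10, 11, 12, 14, 15, from 7 and 8).

Steps most likely to fail:

1. Step 10 (Proposed new method). What may go wrong:
   - dehydration and aromatisation of the aldol adduct before O1 has closed onto C8a, which would give an open-chain resorcinol;
   - acid-induced loss of the upper unit from C8 at the stage of the vinylogous ester;
   - incomplete dianion formation, or enolisation of the aldehyde instead of addition;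
   - loss of H3 from the C4 cation with erosion of the C3 configuration.

   Fallback with known reactions only, setting out from 6 and 14 and coming back at 18. O-Benzylation of 6 (BnBr, Cs2CO3, DMF) should give 3-(benzyloxy)-2-(penta-O-benzylepicatechin-4β-yl)cyclohex-2-en-1-one F1. Stork–Danheiser α′-aldol addition of its kinetic lithium enolate (LiN(i-Pr)2, THF, −78 °C) to 14 should give the β-hydroxy ketone F2. Mesylation and elimination (MsCl, Et3N; then DBU) to the 6-alkylidene enone, followed by isomerisation of the exocyclic double bond into the ring (RhCl3·3H2O cat., EtOH, 80 °C), should aromatise ring A to the open-chain phenol F3. Triflation (PhNTf2, Et3N, CH2Cl2) should give the aryl triflate F4, and desilylation (HF·pyridine, THF) the benzylic alcohol F5. Palladium-catalysed intramolecular C–O coupling (Pd(OAc)2, 2-(di-tert-butylphosphino)-1,1′-binaphthyl, Cs2CO3, toluene, 80 °C) should then close the pyran ring with retention at C2 and give 18.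

2. Step 12. What may go wrong: hydride abstraction at the wrong site (C4–H or C2–H of the upper unit, C2–H of the middle unit) and over-oxidation of the product to the 4-ketone.

   Fallback, setting out from 17 and coming back at 23; step 11 is omitted so that the free 7-OH steers the oxidation. Treatment of 17 with DDQ (1.05 equiv) and 2-ethoxyethanol in CH2Cl2 at −20 °C should pass through the para-quinone methide (C7=O, C4a=C4) and give the 7-hydroxy-4β-(2-ethoxyethoxy) biflavan F6. Coupling with 21 (4 equiv, Me3SiOTf, CH2Cl2, −78 °C) should give the dodeca-O-benzyl trimer F7 with free 7-OH, and hydrogenolysis under the conditions of step 15 should give 23.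

3. Step 4. What may go wrong: O-alkylation or double alkylation of the dione, self-condensation of the cation with ring A of a second molecule, and erosion of the 4β selectivity.

   Fallback, setting out from 4 and coming back at 6; the dione ring is built after the C–C bond. Methyl 5-oxohexanoate is converted (LiN(i-Pr)2, Me3SiCl, THF, −78 °C) into its kinetic silyl enol ether, methyl 5-[(trimethylsilyl)oxy]hex-5-enoate F8. Mukaiyama-type alkylation of 4 with F8 (Me3SiOTf cat., CH2Cl2, −78 °C) should give the δ-keto ester F9 with the 4β configuration. Claisen (Dieckmann-type) cyclisation (KOt-Bu, THF, 0 → 23 °C; then acid) should close the six-membered ring and give 6.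

Further compounds
F1 | step 10 | 3-(benzyloxy)-2-(3,5,7,3′,4′-penta-O-benzylepicatechin-4β-yl)cyclohex-2-en-1-one | O=C1CCCC(OCc2ccccc2)=C1[C@H]1c2c(OCc3ccccc3)cc(OCc3ccccc3)cc2O[C@H](c2ccc(OCc3ccccc3)c(OCc3ccccc3)c2)[C@@H]1OCc1ccccc1
F2 | step 10 | 3-(benzyloxy)-6-[2-(benzyloxy)-3-(3,4-dibenzyloxyphenyl)-1-hydroxy-3-(triethylsilyloxy)propyl]-2-(penta-O-benzylepicatechin-4β-yl)cyclohex-2-en-1-one (O-bearing chain centres as in 14, new centres as a mixture) | O=C1C(C(O)[C@@H](OCc2ccccc2)[C@H](O[Si](CC)(CC)CC)c2ccc(OCc3ccccc3)c(OCc3ccccc3)c2)CCC(OCc2ccccc2)=C1[C@H]1c2c(OCc3ccccc3)cc(OCc3ccccc3)cc2O[C@H](c2ccc(OCc3ccccc3)c(OCc3ccccc3)c2)[C@@H]1OCc1ccccc1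
F3 | step 10 | 3-(benzyloxy)-6-{(2R,3R)-2-(benzyloxy)-3-[3,4-bis(benzyloxy)phenyl]-3-[(triethylsilyl)oxy]propyl}-2-(penta-O-benzylepicatechin-4β-yl)phenol | Oc1c(C[C@@H](OCc2ccccc2)[C@H](O[Si](CC)(CC)CC)c2ccc(OCc3ccccc3)c(OCc3ccccc3)c2)ccc(OCc2ccccc2)c1[C@H]1c2c(OCc3ccccc3)cc(OCc3ccccc3)cc2O[C@H](c2ccc(OCc3ccccc3)c(OCc3ccccc3)c2)[C@@H]1OCc1ccccc1
F4 | step 10 | trifluoromethanesulfonate of phenol F3 | FC(F)(F)S(=O)(=O)Oc1c(C[C@@H](OCc2ccccc2)[C@H](O[Si](CC)(CC)CC)c2ccc(OCc3ccccc3)c(OCc3ccccc3)c2)ccc(OCc2ccccc2)c1[C@H]1c2c(OCc3ccccc3)cc(OCc3ccccc3)cc2O[C@H](c2ccc(OCc3ccccc3)c(OCc3ccccc3)c2)[C@@H]1OCc1ccccc1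
F5 | step 10 | 3-(benzyloxy)-6-{(2R,3R)-2-(benzyloxy)-3-[3,4-bis(benzyloxy)phenyl]-3-hydroxypropyl}-2-(penta-O-benzylepicatechin-4β-yl)phenyl trifluoromethanesulfonate | FC(F)(F)S(=O)(=O)Oc1c(C[C@@H](OCc2ccccc2)[C@H](O)c2ccc(OCc3ccccc3)c(OCc3ccccc3)c2)ccc(OCc2ccccc2)c1[C@H]1c2c(OCc3ccccc3)cc(OCc3ccccc3)cc2O[C@H](c2ccc(OCc3ccccc3)c(OCc3ccccc3)c2)[C@@H]1OCc1ccccc1
F6 | step 12 | octa-O-benzyl epicatechin-(4β→8)-[4β-(2-ethoxyethoxy)epifisetinidol] with free 7-OH on the middle unit | Oc1ccc2[C@H](OCCOCC)[C@@H](OCc3ccccc3)[C@@H](c3ccc(OCc4ccccc4)c(OCc4ccccc4)c3)Oc2c1[C@H]1c2c(OCc3ccccc3)cc(OCc3ccccc3)cc2O[C@H](c2ccc(OCc3ccccc3)c(OCc3ccccc3)c2)[C@@H]1OCc1ccccc1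
F7 | step 12 | dodeca-O-benzyl epicatechin-(4β→8)-epifisetinidol-(4β→8)-catechin with free 7-OH on the middle unit and free 3-OH on the catechin unit | Oc1ccc2[C@H](c3c(OCc4ccccc4)cc(OCc4ccccc4)c4c3O[C@H](c3ccc(OCc5ccccc5)c(OCc5ccccc5)c3)[C@@H](O)C4)[C@@H](OCc3ccccc3)[C@@H](c3ccc(OCc4ccccc4)c(OCc4ccccc4)c3)Oc2c1[C@H]1c2c(OCc3ccccc3)cc(OCc3ccccc3)cc2O[C@H](c2ccc(OCc3ccccc3)c(OCc3ccccc3)c2)[C@@H]1OCc1ccccc1
F8 | step 4 | methyl 5-[(trimethylsilyl)oxy]hex-5-enoate | C=C(O[Si](C)(C)C)CCCC(=O)OC
F9 | step 4 | methyl 5-oxo-6-(3,5,7,3′,4′-penta-O-benzylepicatechin-4β-yl)hexanoate | COC(=O)CCCC(=O)C[C@H]1c2c(OCc3ccccc3)cc(OCc3ccccc3)cc2O[C@H](c2ccc(OCc3ccccc3)c(OCc3ccccc3)c2)[C@@H]1OCc1ccccc1
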